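**Strategy.** The route rests on cutting the two aryl bonds at C2 and C3 of the ring A dihydrobenzofuran (O1–C2–C3, fused to ring A): C3–C5' to ring B and C2–C(4-hydroxyphenyl). These two carbons are treated as the two ends of a vinyl group on ring A, to which the aryl groups are added anti. One palladium-catalysed three-component coupling of an E-alkenylboronate, 4-methoxyphenyllithium and the ring B triflate forms both bonds and both stereocentres. It leaves a C2–B bond that is oxidised and then displaced with inversion by the ring A phenol oxygen. The precursor is a 2-chloro-4-methoxy-6-(methoxymethoxy)styryl boronic ester carrying the bulky mac diol (cis-1,2-dimethylacenaphthylene-1,2-diol) on boron.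

Key step: step 16

Assumption (catalyst sense): the face selectivity of Rh2(R-PTAD)4 in step 12 and of the (Sp,Sp) ligand in step 16 is taken to be the one drawn; if either proves opposite, the mirror-image catalyst is used with nothing else changed.
Assumption (supply): tert-butyl(4-ethynylphenoxy)dimethylsilane 35 is treated as a catalogue alkyne; it is otherwise one silylation away from 4-ethynylphenol.

**Ring A alkenylboronate**

Step 1
Reactants: 1 1-chloro-3,5-dimethoxybenzene
Product: 3 2-chloro-4,6-dimethoxybenzaldehyde, via iminium chloride 2 (not isolated)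
Conditions: POCl3, DMF, 0 → 90 °C; then ice-water
Reagents that add atoms: N,N-dimethylformamide CN(C)C=O; water O
Why: Vilsmeier–Haack formylation should occur at C2, para to one methoxy group and ortho to the other, in preference to the more crowded position between the two methoxy groups, and hydrolysis of iminium 2 releases the aldehyde.

Step 2
Reactants: 3 2-chloro-4,6-dimethoxybenzaldehyde
Product: 4 2-chloro-6-hydroxy-4-methoxybenzaldehyde
Conditions: BCl3, CH2Cl2, −78 → 0 °C; then H2O
Reagents that add atoms: none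
Why: BCl3 chelates between the aldehyde oxygen and the ortho methoxy group, so only that methyl ether is cleaved (chelation-directed demethylation) and the para methoxy group stays.

Step 3
Reactants: 4 2-chloro-6-hydroxy-4-methoxybenzaldehyde
Product: 5 2-chloro-4-methoxy-6-(methoxymethoxy)benzaldehyde
Conditions: MOMCl, i-Pr2NEt, CH2Cl2, 0 °C → rt
Reagents that add atoms: chloromethyl methyl ether COCCl
Why: O-alkylation of the phenol gives the MOM acetal, a small group that masks the future O1 without crowding the alkene and survives organolithium and palladium chemistry.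

Step 4
Reactants: 5 2-chloro-4-methoxy-6-(methoxymethoxy)benzaldehyde; 6 bis[(pinacolato)boryl]methane
Product: 8 (E)-2-[2-chloro-4-methoxy-6-(methoxymethoxy)phenyl]ethenylboronic acid pinacol ester, via lithiated diborylmethane 7 (not isolated)
Conditions: lithium 2,2,6,6-tetramethylpiperidide, THF, 0 °C; then 5, −78 °C → rt
Reagents that add atoms: none
Why: Boron–Wittig olefination, in which lithiated 7 adds to the aldehyde and syn elimination of the boron–oxygen pair from the favoured adduct gives the E-alkenylboronate.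

Step 5
Reactants: 8 E-alkenyl pinacol boronate
Product: 9 (E)-2-[2-chloro-4-methoxy-6-(methoxymethoxy)phenyl]ethenylboronic acid
Conditions: NaIO4, NH4OAc, acetone/H2O, rt
Reagents that add atoms: water O
Why: Periodate cleaves the pinacol released in the hydrolysis equilibrium (oxidative glycol cleavage), which drives a near-neutral conversion to the boronic acid that should leave the MOM acetal and the alkene untouched.

Step 6
Reactants: 10 acenaphthoquinone
Product: 11 cis-1,2-dimethyl-1,2-dihydroacenaphthylene-1,2-diol (meso, "mac" diol)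
Conditions: MeMgBr (3 equiv), THF, −78 °C → rt; then H2O; crystallisation of the cis diol
Reagents that add atoms: methylmagnesium bromide C[Mg]Br
Why: Double Grignard addition to the 1,2-diketone gives the tertiary 1,2-diol, and the cis (meso) isomer, the only one able to bridge one boron atom, is separated by crystallisation.

Step 7
Reactants: 9 E-alkenylboronic acid; 11 mac diol
Product: 12 (E)-2-[2-chloro-4-methoxy-6-(methoxymethoxy)phenyl]ethenylboronic acid mac ester
Conditions: MgSO4, toluene, 60 °C
Reagents that add atoms: none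
Why: Dehydrative esterification of a boronic acid with a cis-1,2-diol; the bulky mac ester is chosen over pinacol because β-substituted alkenyl pinacol boronates tend to transfer the alkenyl group directly to palladium instead of undergoing the metallate shift.

**Ring B triflate**

Step 8
Reactants: 13 5-bromo-2-hydroxy-3-methoxybenzaldehyde; 14 4-methoxybenzyl chloride
Product: 15 5-bromo-3-methoxy-2-[(4-methoxybenzyl)oxy]benzaldehyde
Conditions: K2CO3, DMF, 60 °C
Reagents that add atoms: none
Why: Williamson etherification of the phenol installs the 4-methoxybenzyl group whose CH2 becomes C2' with its aryl substituent.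

Step 9
Reactants: 15 aldehyde; 16 1-bromo-3,5-dimethoxybenzene
Product: 18 [5-bromo-3-methoxy-2-[(4-methoxybenzyl)oxy]phenyl](3,5-dimethoxyphenyl)methanol (racemic), via aryl Grignard reagent 17 (not isolated)
Conditions: 16, Mg, THF, rt; then 15, 0 °C → rt; then H2O
Reagents that add atoms: none
Why: Grignard addition of 17 to the aldehyde is much faster than magnesium–bromine exchange at the ring bromide and gives a diarylmethanol whose stereocentre is erased in the next step.

Step 10
Reactants: 18 diarylmethanol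
Product: 19 [5-bromo-3-methoxy-2-[(4-methoxybenzyl)oxy]phenyl](3,5-dimethoxyphenyl)methanone
Conditions: Dess–Martin periodinane, CH2Cl2, rt
Reagents that add atoms: none
Why: Dess–Martin oxidation of a secondary diaryl carbinol to the ketone under neutral conditions that leave the 4-methoxybenzyl ether and the aryl bromide intact.

Step 11
Reactants: 19 diaryl ketone
Product: 20 hydrazone of ketone 19 (E/Z mixture)
Conditions: N2H4·H2O, AcOH (cat.), EtOH, 80 °C
Reagents that add atoms: hydrazine NN
Why: Acid-catalysed condensation of the benzophenone with excess hydrazine gives the free hydrazone needed as a diazo precursor.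

Step 12
Reactants: 20 hydrazone
Product: 22 (2S,3R)-5-bromo-3-(3,5-dimethoxyphenyl)-7-methoxy-2-(4-methoxyphenyl)-2,3-dihydro-1-benzofuran (2,3-cis), via diaryldiazomethane 21 (not isolated)
Conditions: MnO2, MeCN, 0 °C; filtration; Rh2(R-PTAD)4 [dirhodium tetrakis((R)-1-adamantyl-N-phthalimidoacetate)] (1 mol %), 0 °C → rt
Reagents that add atoms: none
Why: MnO2 dehydrogenates the hydrazone to diazo compound 21, and the chiral dirhodium carboxylate converts it into a donor/donor carbene that inserts into the ether-activated benzylic C–H bond through a five-membered transition state (intramolecular 1,5 C–H insertion), the catalyst setting C3' as R and the concerted insertion giving the 2,3-cis ring.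

Step 13
Reactants: 22 cis-dihydrobenzofuran
Product: 23 (2R,3R)-5-bromo-3-(3,5-dimethoxyphenyl)-7-methoxy-2-(4-methoxyphenyl)-2,3-dihydro-1-benzofuran (2,3-trans)
Conditions: CF3CO2H, CH2Cl2, 0 °C → rt
Reagents that add atoms: none
Why: Acid reversibly ionises the O1'–C2' bond to a 4-methoxybenzylic cation that recloses to the thermodynamically preferred trans isomer (acid-mediated epimerisation), so C2' becomes R under control of the untouched C3'.

Step 14
Reactants: 23 trans-bromide
Product: 24 (2R,3R)-3-(3,5-dimethoxyphenyl)-7-methoxy-2-(4-methoxyphenyl)-2,3-dihydro-1-benzofuran-5-ol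
Conditions: Pd2(dba)3 (2 mol %), tBuXPhos (8 mol %), KOH, 1,4-dioxane/H2O, 100 °C; then aq. HCl
Reagents that add atoms: potassium hydroxide [K+].[OH-]
Why: Palladium-catalysed hydroxylation of an aryl bromide with hydroxide (C–O coupling with a bulky biarylphosphine) gives the phenol, and the base-stable trans-dihydrobenzofuran and methyl ethers should be unaffected.

Step 15
Reactants: 24 phenol
Product: 25 (2R,3R)-3-(3,5-dimethoxyphenyl)-7-methoxy-2-(4-methoxyphenyl)-2,3-dihydro-1-benzofuran-5-yl trifluoromethanesulfonate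
Conditions: Tf2O, pyridine, CH2Cl2, 0 °C
Reagents that add atoms: trifluoromethanesulfonic anhydride O=S(=O)(OS(=O)(=O)C(F)(F)F)C(F)(F)F
Why: O-Sulfonylation of the phenol gives the aryl triflate, the electrophile best suited to a halide-free conjunctive coupling.

**Key step and endgame**

Step 16
Reactants: 12 E-alkenyl mac boronate; 26 4-bromoanisole; 25 ring B triflate
Product: 29 (1R,2S)-2-[2-chloro-4-methoxy-6-(methoxymethoxy)phenyl]-2-[(2R,3R)-3-(3,5-dimethoxyphenyl)-7-methoxy-2-(4-methoxyphenyl)-2,3-dihydro-1-benzofuran-5-yl]-1-(4-methoxyphenyl)ethylboronic acid mac ester, via 4-methoxyphenyllithium 27 (not isolated), via lithium borate complex 28 (not isolated)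
Conditions: 26, n-BuLi, THF, −78 °C; then 12, −78 °C → rt; volatiles removed; Pd(OAc)2 (5 mol %), (Sp,Sp)-1,1'-bis[bis(3,5-dimethylphenyl)phosphino]-2,2'-bis[(R)-α-(dimethylamino)benzyl]ferrocene (6 mol %), 25, THF, 60 °C
Reagents that add atoms: none
Why: Proposed new method: zerovalent palladium inserts into the C5'–OTf bond of 25 and the resulting cationic arylpalladium species binds the E-alkene of ate complex 28 on the face chosen by the ferrocenyl bisphosphine, which triggers a 1,2-shift of the 4-methoxyphenyl group from boron to C2 anti to palladium at C3, and C–C reductive elimination with retention then joins ring B to C3. The closest known reaction type is the palladium-catalysed enantioselective conjunctive cross-coupling of alkenylboron ate complexes with aryl triflates, including β-alkyl-substituted alkenyl mac boronates; a β-aryl group with two ortho substituents combined with an aryl migrating group lies outside that scope. No ring is closed in this step. C3 (S) is set by catalyst-controlled enantioface selection and C2 (R) by the stereospecific anti addition across the E-alkene, so both centres arise as one diastereomer with C2 configured for invertive O1–C2 closure. The step needs the metallate shift to outrun direct alkenyl transmetallation and the triflate to react in preference to the ring A chloride. The bulky mac diol on boron, the halide-free ate complex and the far higher reactivity of the C–OTf bond should secure this, and the small MOM group keeps the alkene accessible.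

Step 17
Reactants: 29 conjunctive-coupling product
Product: 31 (1R,2S)-2-(2-chloro-6-hydroxy-4-methoxyphenyl)-2-[(2R,3R)-dihydrobenzofuran-5-yl]-1-(4-methoxyphenyl)ethylboronic acid mac ester (free ring A phenol), via aryl trimethylsilyl ether 30 (not isolated)
Conditions: Me3SiOTf, 2,2'-bipyridyl, MeCN, 0 °C → rt; then H2O
Reagents that add atoms: none
Why: The silyl triflate–bipyridyl pair converts an aromatic MOM ether into the aryl silyl ether without protic acid (chemoselective MOM cleavage) and water hydrolyses it to the phenol, so the acid-labile 2-aryl-dihydrobenzofuran of ring B and the benzylic C–B bond are spared.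

Step 18
Reactants: 31 phenol boronate
Product: 32 (1R,2S)-2-(2-chloro-6-hydroxy-4-methoxyphenyl)-2-[(2R,3R)-3-(3,5-dimethoxyphenyl)-7-methoxy-2-(4-methoxyphenyl)-2,3-dihydro-1-benzofuran-5-yl]-1-(4-methoxyphenyl)ethanol
Conditions: NaBO3·4H2O, THF/H2O, rt
Reagents that add atoms: sodium perborate [Na+].[Na+].O[B-]1(O)OO[B-](O)(O)OO1
Why: Perborate oxidation of the secondary boronic ester proceeds by 1,2-migration of carbon from boron to oxygen with retention, giving the (R)-carbinol at C2 without touching C3.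

Step 19
Reactants: 32 phenol–alcohol
Product: 33 (2S,3S)-4-chloro-3-[(2R,3R)-3-(3,5-dimethoxyphenyl)-7-methoxy-2-(4-methoxyphenyl)-2,3-dihydro-1-benzofuran-5-yl]-6-methoxy-2-(4-methoxyphenyl)-2,3-dihydro-1-benzofuran
Conditions: PPh3, DIAD, THF, 0 °C → rt
Reagents that add atoms: none
Why: Intramolecular Mitsunobu etherification in which the phenol displaces the oxyphosphonium of the benzylic alcohol in a 5-exo-tet SN2 closure of O1–C2 with inversion, turning (R)-C2 into (S)-C2 and giving the 2,3-trans ring, which is also the thermodynamic outcome should any ionisation intervene.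

Step 20
Reactants: 33 hexamethyl ether
Product: 34 (2S,3S)-4-chloro-3-[(2R,3R)-3-(3,5-dihydroxyphenyl)-7-hydroxy-2-(4-hydroxyphenyl)-2,3-dihydro-1-benzofuran-5-yl]-2-(4-hydroxyphenyl)-2,3-dihydro-1-benzofuran-6-ol
Conditions: BBr3, CH2Cl2, −78 °C → rt; then MeOH, H2O
Reagents that add atoms: none
Why: BBr3 cleaves all six aryl methyl ethers (Lewis acid demethylation) at a stage where no stilbene is present, so acid-induced Z/E isomerisation or cyclisation of the alkene cannot occur, and the trans-dihydrobenzofurans and the aryl chloride should persist.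

Step 21
Reactants: 35 tert-butyl(4-ethynylphenoxy)dimethylsilane
Product: 36 (Z)-2-[4-(tert-butyldimethylsilyloxy)phenyl]ethenylboronic acid pinacol ester
Conditions: HBpin, [Rh(cod)Cl]2 (1.5 mol %), P(i-Pr)3 (6 mol %), Et3N, cyclohexane, rt
Reagents that add atoms: pinacolborane [H]B1OC(C)(C)C(C)(C)O1
Why: Rhodium-catalysed trans-hydroboration of a terminal alkyne proceeds through a rhodium vinylidene and places boron cis to the aryl group, giving the Z-alkenylboronate.

Step 22
Reactants: 34 chloro hexaphenol; 36 Z-alkenylboronate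
Product: 38 5-[(2R,3R)-7-hydroxy-5-[(2S,3S)-6-hydroxy-2-(4-hydroxyphenyl)-4-[(Z)-2-(4-hydroxyphenyl)ethenyl]-2,3-dihydro-1-benzofuran-3-yl]-2-(4-hydroxyphenyl)-2,3-dihydro-1-benzofuran-3-yl]benzene-1,3-diol (CNP0172909.2), via target silyl ether 37 (not isolated)
Conditions: Pd(OAc)2 (5 mol %), SPhos (10 mol %), K3PO4, 1,4-dioxane/H2O (degassed), 80 °C, dark; then Bu4NF, rt
Reagents that add atoms: none
Why: Suzuki–Miyaura coupling in which SPhos-ligated zerovalent palladium inserts into the hindered C4–Cl bond, the Z-alkenylboronate couples with retention of geometry in the presence of free phenolates, and fluoride then removes the aryl silyl ether to release the target.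

**Compound list**

1 | 1-chloro-3,5-dimethoxybenzene | COc1cc(Cl)cc(OC)c1 | starting material
2 | N-(2-chloro-4,6-dimethoxybenzylidene)-N-methylmethanaminium chloride | C[N+](C)=Cc1c(Cl)cc(OC)cc1OC.[Cl-] | intermediate
3 | 2-chloro-4,6-dimethoxybenzaldehyde | COc1cc(Cl)c(C=O)c(OC)c1 | intermediate
4 | 2-chloro-6-hydroxy-4-methoxybenzaldehyde | COc1cc(O)c(C=O)c(Cl)c1 | intermediate
5 | 2-chloro-4-methoxy-6-(methoxymethoxy)benzaldehyde | COCOc1cc(OC)cc(Cl)c1C=O | intermediate
6 | bis[(pinacolato)boryl]methane | CC1(C)OB(CB2OC(C)(C)C(C)(C)O2)OC1(C)C | starting material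
7 | lithio-bis[(pinacolato)boryl]methane | [Li]C(B1OC(C)(C)C(C)(C)O1)B1OC(C)(C)C(C)(C)O1 | intermediate
8 | (E)-2-[2-chloro-4-methoxy-6-(methoxymethoxy)phenyl]ethenylboronic acid pinacol ester | COCOc1cc(OC)cc(Cl)c1/C=C/B1OC(C)(C)C(C)(C)O1 | intermediate
9 | (E)-2-[2-chloro-4-methoxy-6-(methoxymethoxy)phenyl]ethenylboronic acid | COCOc1cc(OC)cc(Cl)c1/C=C/B(O)O | intermediate
10 | acenaphthoquinone | O=C1C(=O)c2cccc3cccc1c23 | starting material
11 | cis-1,2-dimethyl-1,2-dihydroacenaphthylene-1,2-diol (mac diol, meso) | C[C@@]1(O)c2cccc3cccc(c23)[C@]1(C)O | intermediate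
12 | (E)-2-[2-chloro-4-methoxy-6-(methoxymethoxy)phenyl]ethenylboronic acid mac ester | COCOc1cc(OC)cc(Cl)c1/C=C/B1O[C@]2(C)c3cccc4cccc(c34)[C@]2(C)O1 | intermediate
13 | 5-bromo-2-hydroxy-3-methoxybenzaldehyde | COc1cc(Br)cc(C=O)c1O | starting material
14 | 4-methoxybenzyl chloride | COc1ccc(CCl)cc1 | starting material
15 | 5-bromo-3-methoxy-2-[(4-methoxybenzyl)oxy]benzaldehyde | COc1ccc(COc2c(OC)cc(Br)cc2C=O)cc1 | intermediate
16 | 1-bromo-3,5-dimethoxybenzene | COc1cc(Br)cc(OC)c1 | starting material
17 | 3,5-dimethoxyphenylmagnesium bromide | COc1cc(OC)cc([Mg]Br)c1 | intermediate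
18 | [5-bromo-3-methoxy-2-[(4-methoxybenzyl)oxy]phenyl](3,5-dimethoxyphenyl)methanol (racemic) | COc1ccc(COc2c(OC)cc(Br)cc2C(O)c2cc(OC)cc(OC)c2)cc1 | intermediate
19 | [5-bromo-3-methoxy-2-[(4-methoxybenzyl)oxy]phenyl](3,5-dimethoxyphenyl)methanone | COc1ccc(COc2c(OC)cc(Br)cc2C(=O)c2cc(OC)cc(OC)c2)cc1 | intermediate
20 | hydrazone of ketone 19 | COc1ccc(COc2c(OC)cc(Br)cc2C(=NN)c2cc(OC)cc(OC)c2)cc1 | intermediate
21 | diaryldiazomethane from 20 | COc1ccc(COc2c(OC)cc(Br)cc2C(=[N+]=[N-])c2cc(OC)cc(OC)c2)cc1 | intermediate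
22 | (2S,3R)-5-bromo-3-(3,5-dimethoxyphenyl)-7-methoxy-2-(4-methoxyphenyl)-2,3-dihydro-1-benzofuran (cis) | Brc1cc(OC)c2c(c1)[C@@H](c1cc(OC)cc(OC)c1)[C@@H](c1ccc(OC)cc1)O2 | intermediate
23 | (2R,3R)-5-bromo-3-(3,5-dimethoxyphenyl)-7-methoxy-2-(4-methoxyphenyl)-2,3-dihydro-1-benzofuran (trans) | Brc1cc(OC)c2c(c1)[C@@H](c1cc(OC)cc(OC)c1)[C@H](c1ccc(OC)cc1)O2 | intermediate
24 | (2R,3R)-3-(3,5-dimethoxyphenyl)-7-methoxy-2-(4-methoxyphenyl)-2,3-dihydro-1-benzofuran-5-ol | Oc1cc(OC)c2c(c1)[C@@H](c1cc(OC)cc(OC)c1)[C@H](c1ccc(OC)cc1)O2 | intermediate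
25 | (2R,3R)-3-(3,5-dimethoxyphenyl)-7-methoxy-2-(4-methoxyphenyl)-2,3-dihydro-1-benzofuran-5-yl trifluoromethanesulfonate | FC(F)(F)S(=O)(=O)Oc1cc(OC)c2c(c1)[C@@H](c1cc(OC)cc(OC)c1)[C@H](c1ccc(OC)cc1)O2 | intermediate
26 | 4-bromoanisole | COc1ccc(Br)cc1 | starting material
27 | 4-methoxyphenyllithium | [Li]c1ccc(OC)cc1 | intermediate
28 | lithium (E)-alkenyl(4-methoxyphenyl)borate of 12 (configuration at boron undefined) | [Li+].COCOc1cc(OC)cc(Cl)c1/C=C/[B-]1(c2ccc(OC)cc2)O[C@]2(C)c3cccc4cccc(c34)[C@]2(C)O1 | intermediate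
29 | (1R,2S)-1,2,2-triarylethylboronic acid mac ester (C1: B and 4-methoxyphenyl; C2: MOM-protected ring A aryl and ring B dihydrobenzofuran-5-yl) | COCOc1cc(OC)cc(Cl)c1[C@H](c1cc(OC)c2c(c1)[C@@H](c1cc(OC)cc(OC)c1)[C@H](c1ccc(OC)cc1)O2)[C@H](c1ccc(OC)cc1)B1O[C@]2(C)c3cccc4cccc(c34)[C@]2(C)O1 | intermediate
30 | aryl trimethylsilyl ether of 31 | C[Si](C)(C)Oc1cc(OC)cc(Cl)c1[C@H](c1cc(OC)c2c(c1)[C@@H](c1cc(OC)cc(OC)c1)[C@H](c1ccc(OC)cc1)O2)[C@H](c1ccc(OC)cc1)B1O[C@]2(C)c3cccc4cccc(c34)[C@]2(C)O1 | intermediate
31 | (1R,2S)-triarylethylboronic acid mac ester with free ring A phenol | Oc1cc(OC)cc(Cl)c1[C@H](c1cc(OC)c2c(c1)[C@@H](c1cc(OC)cc(OC)c1)[C@H](c1ccc(OC)cc1)O2)[C@H](c1ccc(OC)cc1)B1O[C@]2(C)c3cccc4cccc(c34)[C@]2(C)O1 | intermediate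
32 | (1R,2S)-2-(2-chloro-6-hydroxy-4-methoxyphenyl)-2-[(2R,3R)-dihydrobenzofuran-5-yl]-1-(4-methoxyphenyl)ethanol | Oc1cc(OC)cc(Cl)c1[C@H](c1cc(OC)c2c(c1)[C@@H](c1cc(OC)cc(OC)c1)[C@H](c1ccc(OC)cc1)O2)[C@H](c1ccc(OC)cc1)O | intermediate
33 | (2S,3S)-4-chloro-3-[(2R,3R)-3-(3,5-dimethoxyphenyl)-7-methoxy-2-(4-methoxyphenyl)-2,3-dihydro-1-benzofuran-5-yl]-6-methoxy-2-(4-methoxyphenyl)-2,3-dihydro-1-benzofuran | Clc1cc(OC)cc2c1[C@H](c1cc(OC)c3c(c1)[C@@H](c1cc(OC)cc(OC)c1)[C@H](c1ccc(OC)cc1)O3)[C@@H](c1ccc(OC)cc1)O2 | intermediate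
34 | (2S,3S)-4-chloro-3-[(2R,3R)-3-(3,5-dihydroxyphenyl)-7-hydroxy-2-(4-hydroxyphenyl)-2,3-dihydro-1-benzofuran-5-yl]-2-(4-hydroxyphenyl)-2,3-dihydro-1-benzofuran-6-ol | Clc1cc(O)cc2c1[C@H](c1cc(O)c3c(c1)[C@@H](c1cc(O)cc(O)c1)[C@H](c1ccc(O)cc1)O3)[C@@H](c1ccc(O)cc1)O2 | intermediate
35 | tert-butyl(4-ethynylphenoxy)dimethylsilane | C#Cc1ccc(O[Si](C)(C)C(C)(C)C)cc1 | starting material
36 | (Z)-2-[4-(tert-butyldimethylsilyloxy)phenyl]ethenylboronic acid pinacol ester | CC(C)(C)[Si](C)(C)Oc1ccc(/C=C\B2OC(C)(C)C(C)(C)O2)cc1 | intermediate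
37 | 4-O-tert-butyldimethylsilyl ether of the target (at the stilbene phenol) | CC(C)(C)[Si](C)(C)Oc1ccc(/C=C\c2cc(O)cc3c2[C@H](c2cc(O)c4c(c2)[C@@H](c2cc(O)cc(O)c2)[C@H](c2ccc(O)cc2)O4)[C@@H](c2ccc(O)cc2)O3)cc1 | intermediate
38 | CNP0172909.2 | Oc1ccc(/C=C\c2cc(O)cc3c2[C@H](c2cc(O)c4c(c2)[C@@H](c2cc(O)cc(O)c2)[C@H](c2ccc(O)cc2)O4)[C@@H](c2ccc(O)cc2)O3)cc1 | target

**Step count and risk**

Total step count: 22. Longest linear sequence: 14 steps (steps 8–15, 16, 17–20 and 22, from 13 to 38).

Steps most likely to fail: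

1. Step 16 (Proposed new method). The hindered β-aryl alkene may fail to bind palladium, or the ate complex may transfer its alkenyl group directly to palladium, and enantioface selection may be eroded by the chiral triflate. The fallback uses known chemistry, the carbonyl addition and rhodium-carbene C–H insertion already applied to ring B. It sets out from phenol aldehyde 4 and bromide 23 and returns at 33. Aldehyde 4 is O-alkylated with 14 (K2CO3, DMF) to 2-chloro-4-methoxy-6-[(4-methoxybenzyl)oxy]benzaldehyde F1. Bromide 23 undergoes bromine–lithium exchange (n-BuLi, THF, −78 °C) to the 5-lithio dihydrobenzofuran F2, which adds to F1 to give diarylmethanol F3. Dess–Martin oxidation gives diaryl ketone F4, hydrazine gives hydrazone F5, and MnO2 gives diaryldiazomethane F6. Rh2(S-PTAD)4 then inserts the carbene into the 4-methoxybenzylic C–H bond to give the cis-(2R,3S) ring A dihydrobenzofuran F7, and CF3CO2H epimerises C2 to deliver 33.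

2. Step 22. Oxidative addition into the ortho-substituted, electron-rich C–Cl bond of the polyphenolate may be slow, leaving time for protodeboronation of the Z-alkenylboronate, drift of the alkene geometry towards E, or air oxidation of the phenolates. The fallback replaces the direct coupling by a protect–couple–deprotect sequence on a neutral, less electron-rich substrate. It sets out from 34 and returns at 38. Peracetylation (Ac2O, pyridine) gives chloro hexaacetate F8, anhydrous Suzuki coupling with 36 (Pd(OAc)2, SPhos, K3PO4, toluene) gives the Z-stilbene hexaacetate silyl ether F9, and K2CO3 in MeOH removes the six acetates and the silyl group together.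

3. Step 19. Activation of the crowded secondary alcohol may be slow, so that elimination towards a triarylethene competes with ring closure. The fallback abandons the SN2 displacement for a cation-mediated closure. It sets out from 32 and returns at 33: catalytic TsOH (or BF3·OEt2) in CH2Cl2 at 0 °C ionises the 4-methoxybenzylic alcohol and the ring A phenol traps the cation, the existing C3 centre and thermodynamic control favouring the 2,3-trans ring. This fallback adds no compound to the list (F0).

**Further compounds**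

F1 | step 16 | 2-chloro-4-methoxy-6-[(4-methoxybenzyl)oxy]benzaldehyde | COc1ccc(COc2cc(OC)cc(Cl)c2C=O)cc1
F2 | step 16 | [(2R,3R)-3-(3,5-dimethoxyphenyl)-7-methoxy-2-(4-methoxyphenyl)-2,3-dihydro-1-benzofuran-5-yl]lithium | [Li]c1cc(OC)c2c(c1)[C@@H](c1cc(OC)cc(OC)c1)[C@H](c1ccc(OC)cc1)O2
F3 | step 16 | [2-chloro-4-methoxy-6-[(4-methoxybenzyl)oxy]phenyl][(2R,3R)-dihydrobenzofuran-5-yl]methanol (carbinol epimers) | COc1ccc(COc2cc(OC)cc(Cl)c2C(O)c2cc(OC)c3c(c2)[C@@H](c2cc(OC)cc(OC)c2)[C@H](c2ccc(OC)cc2)O3)cc1
F4 | step 16 | [2-chloro-4-methoxy-6-[(4-methoxybenzyl)oxy]phenyl][(2R,3R)-dihydrobenzofuran-5-yl]methanone | COc1ccc(COc2cc(OC)cc(Cl)c2C(=O)c2cc(OC)c3c(c2)[C@@H](c2cc(OC)cc(OC)c2)[C@H](c2ccc(OC)cc2)O3)cc1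
F5 | step 16 | hydrazone of ketone F4 | COc1ccc(COc2cc(OC)cc(Cl)c2C(=NN)c2cc(OC)c3c(c2)[C@@H](c2cc(OC)cc(OC)c2)[C@H](c2ccc(OC)cc2)O3)cc1
F6 | step 16 | diaryldiazomethane from F5 | COc1ccc(COc2cc(OC)cc(Cl)c2C(=[N+]=[N-])c2cc(OC)c3c(c2)[C@@H](c2cc(OC)cc(OC)c2)[C@H](c2ccc(OC)cc2)O3)cc1
F7 | step 16 | (2R,3S)-4-chloro-3-[(2R,3R)-dihydrobenzofuran-5-yl]-6-methoxy-2-(4-methoxyphenyl)-2,3-dihydro-1-benzofuran (2,3-cis epimer of 33) | Clc1cc(OC)cc2c1[C@H](c1cc(OC)c3c(c1)[C@@H](c1cc(OC)cc(OC)c1)[C@H](c1ccc(OC)cc1)O3)[C@H](c1ccc(OC)cc1)O2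
F8 | step 22 | hexaacetate of chloro hexaphenol 34 | Clc1cc(OC(C)=O)cc2c1[C@H](c1cc(OC(C)=O)c3c(c1)[C@@H](c1cc(OC(C)=O)cc(OC(C)=O)c1)[C@H](c1ccc(OC(C)=O)cc1)O3)[C@@H](c1ccc(OC(C)=O)cc1)O2
F9 | step 22 | hexaacetate tert-butyldimethylsilyl ether of the target (Z) | CC(C)(C)[Si](C)(C)Oc1ccc(/C=C\c2cc(OC(C)=O)cc3c2[C@H](c2cc(OC(C)=O)c4c(c2)[C@@H](c2cc(OC(C)=O)cc(OC(C)=O)c2)[C@H](c2ccc(OC(C)=O)cc2)O4)[C@@H](c2ccc(OC(C)=O)cc2)O3)cc1
F0 | step 19 | none | none
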